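(All constants were chosen freely; the result is computed.)

Read at 25 h, late in a radical run, monomer in chains is the time integral of what the growing radical has added, so that integral is the thing to reckon.

common to all: free monomer 0.50 M; initiator 5 mol%; time 25 h
- south: at 80 °C until 5.0 h, from then on at 50 °C
- west: temperature 50 °C
- east: temperature 65 °C
- north-west: temperature 80 °C

    initiator → 2 initiating radical (k1 = 9.36 × 10⁻⁶ /s, Ea1 = 124 kJ/mol)
    free monomer + initiating radical → growing radical + monomer in chains (k2 = 3620 /M/s, Ea2 = 37.0 kJ/mol)
    free monomer + growing radical → monomer in chains + growing radical, rate k3*[growing radical]*[free monomer] (k3 = 123 /M/s, Ea3 = 45.0 kJ/mol)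
    2 growing radical → dead chain (k4 = 2 × 10⁷ /M/s, Ea4 = 24.0 kJ/mol)
    free monomer + monomer in chains ⇌ idle adduct, settled at all times (K5 = 3.87 /M, ΔH5 = −76.0 kJ/mol)
    2 free monomer → homo dimer (k6 = 3.62 × 10⁻⁶ /M/s, Ea6 = 81.0 kJ/mol)
    free monomer ⇌ dormant form (K7 = 1.9, k7 = 2.44 × 10⁻⁴ /s, Ea7 = 115 kJ/mol, ΔH7 = −35.0 kJ/mol)
    (constants at 80 °C)

- a species is counted by the free monomer in it: one idle adduct or homo dimer counts as two
- amounts and yields of monomer in chains count idle adduct too
- a step written with two of one species runs at k times the square of its concentration and takes two of it each time
- at 80 °C the constants are as listed, elsewhere as the activation energies and enthalpies make them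
- in an amount of monomer in chains, one idle adduct counts as one monomer in chains

- which flask leads in amount of monomer in chains, in percent of the free monomer charged ("all alike" within 1.5 percentage points) (south / west / east / north-west / all alike)
- how much monomer in chains is there at the end, in percent of the free monomer charged: south
- how much monomer in chains is there at the end, in percent of the free monomer charged: west
- how much monomer in chains is there at the end, in percent of the free monomer charged: east
- how much monomer in chains is there at the end, in percent of the free monomer charged: north-west

**Radical level.** This reckoning is my own and follows north-west, where every constant stands as listed. Each decomposition of initiator (I, rate constant kd) gives a pair of radicals, and each termination (constant kt) removes a pair. So the growing radical settles at R = √(kd·[I]/kt). With the charge of 0.0250 M of initiator this gives a starting level Rs of 1.08 × 10⁻⁷ M. A growing radical lives 0.231 s, far shorter than the run, so the steady level may be used.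

**Exposure.** Initiator falls as exp(−kd·t), so R falls at the half rate, as exp(−kd·t/2). Free monomer is consumed pseudo-first-order, with constant kp·R, where kp belongs to the propagation step. That rate integrates in closed form to Θ = 2·kp·Rs/kd·(1 − exp(−kd·t/2)), which for north-west comes to 0.977. This is the propagation exposure, the time integral of kp·R.

**Free share.** Free monomer and dormant form balance with constant K of 1.9, so the free share φ of that pool is 1/(1+K), or 0.345. The balance comes within 0.746 h, far shorter than the run. The pool therefore shrinks by exp(−φΘ), which puts 28.6 % of the charge into chains. Each initiating radical adds one more monomer, a further 5.69 %. The first number for north-west is 34.3 %.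

**Weak link.** The constant φ is the weak link, and two corrections reforge it. Free monomer starts as the whole pool, and its excess over φ dies within that relaxation time while R is still near Rs, which adds 0.0234 to φΘ. Against this, idle adduct ties free monomer away from the pool. Its balance at the end gives 9.37 % of the charge, with each idle adduct counted once. Taken at the mean of its rise, that costs 1.58 %. The number I commit to for north-west is 34.4 %.

**The forecast.** The forecast puts north-west ahead, with 33 % there, 12.2 % in south, 11.6 % in east and 4.6 % in west. Its grounds begin: “I took the radical level as steady from initiator decomposition against termination”. For north-west its figure stands below mine.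

**The flasks.** The leader is north-west at 32.2 %, with south at 11.7 %, east at 10.6 % and west at 4.43 %. Termination of growing radical is the main reason that the exposure of 0.977 leaves north-west at 32.2 %: with that step struck out, the same run gives >99.9 %. South, at the temperature of north-west until 5.00 h, has an exposure of 0.230 by then, which gives 11.3 % by the same sum, and the south flask holds 10.7 % at that moment.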